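**Retrosynthetic overview**

1. Feature: in ring A (C5–C10) the C6=C7–acetyl unit lies between quaternary C5 and oxygenated C8. It maps onto but-3-yn-2-one added across a 1-oxy diene C5=C10–C9=C8 mounted on ring B (C1–C5, C10; C3 OAc, C4 Me, C5 Me).
2. Endgame: the C9 angelate and the C10 tertiary alcohol come from SN2 opening, at C9, of a 9β,10β-epoxy-8-ketone by angelate. The oxirane comes from the C9=C10 bond of the cycloadduct, and C8=O from its C8 ether.
3. Key disconnection: C5–C6 and C7–C8 by Diels–Alder reaction of the (E)-dienol PMB ether of ring B with but-3-yn-2-one. Ring B is carried from the start; ring A is closed in this step.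
4. Diene: C8–O by copper-promoted coupling of 4-methoxybenzyl alcohol with an (E)-dienylboronate; C10–C9 by Suzuki coupling of a tetrasubstituted enol triflate.
5. Triflate: from conjugate reduction and enolate trapping of (S)-4-acetoxy-2,3-dimethylcyclohex-2-enone (sets C4). That enone comes from CBS reduction (sets C3), acetylation and allylic oxidation of 2,3-dimethylcyclohex-2-en-1-one.

Key step: step 8

Remark: locants on the bicyclic compounds are those of the eremophilane skeleton (ring B = C1–C5, C10; ring A = C5–C10); β is the face of the C5 methyl group, α the opposite face.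

**Route**

Step 1
Reactants: 1 2,3-dimethylcyclohex-2-en-1-one
Product: 2 (S)-2,3-dimethylcyclohex-2-en-1-ol
Conditions: (R)-Me-CBS oxazaborolidine (10 mol%), BH3·SMe2, THF, −20 °C; MeOH quench
Reagents that add atoms: none
Why: Corey–Bakshi–Shibata reduction, in which the oxazaborolidine–borane complex treats the α-methylated alkenyl arm as the large group and delivers hydride to one carbonyl face, so the (R)-catalyst should give the (S)-carbinol (later C3).

Step 2
Reactants: 2 (S)-2,3-dimethylcyclohex-2-en-1-ol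
Product: 3 (S)-2,3-dimethylcyclohex-2-en-1-yl acetate
Conditions: Ac2O, Et3N, DMAP (cat.), CH2Cl2, 0 °C → rt
Reagents that add atoms: acetic anhydride, CC(=O)OC(C)=O
Why: DMAP-catalysed O-acylation of the secondary allylic alcohol installs the C3 acetate of the target at the outset and leaves the stereocentre untouched.

Step 3
Reactants: 3 (S)-2,3-dimethylcyclohex-2-en-1-yl acetate
Product: 4 (S)-2,3-dimethyl-4-oxocyclohex-2-en-1-yl acetate
Conditions: Rh2(cap)4 (1 mol%; cap = caprolactamate), t-BuOOH (70% aq., 5 equiv), K2CO3 (0.5 equiv), CH2Cl2, rt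
Reagents that add atoms: tert-butyl hydroperoxide, CC(C)(C)OO
Why: Allylic C–H oxidation by the tert-butylperoxyl radical chain that the dirhodium caprolactamate sustains (the type that turns 3-acetoxy-Δ5-steroids into their 7-ketones) converts the ring CH2 next to the tetrasubstituted alkene into the enone carbonyl, the C–H geminal to the acetate being deactivated and the methyl C–H bonds being primary.

Step 4
Reactants: 4 (S)-2,3-dimethyl-4-oxocyclohex-2-en-1-yl acetate
Product: 5 (1S,2R)-4-{[diethoxy(methyl)silyl]oxy}-2,3-dimethylcyclohex-3-en-1-yl acetate (used crude)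
Conditions: (IPr)CuCl (3 mol%; IPr = 1,3-bis(2,6-diisopropylphenyl)imidazol-2-ylidene), NaOt-Bu (3 mol%), (EtO)2MeSiH (1.5 equiv), toluene, 0 °C → rt
Reagents that add atoms: diethoxy(methyl)silane, CCO[SiH](C)OCC
Why: Copper hydride 1,4-hydrosilylation (conjugate reduction), in which the ligated Cu–H delivers hydride to the β-carbon anti to the acetoxy group that A(1,2) strain with the β-methyl holds pseudoaxial, so the new methyl-bearing centre (later C4) is cis to the acetate and the silyl enol ether fixes the double bond on the tetrasubstituted side.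

Step 5
Reactants: 5 (1S,2R)-4-{[diethoxy(methyl)silyl]oxy}-2,3-dimethylcyclohex-3-en-1-yl acetate
Product: 6 (1S,2R)-2,3-dimethyl-4-{[(trifluoromethyl)sulfonyl]oxy}cyclohex-3-en-1-yl acetate
Conditions: PhNTf2 (1.3 equiv), CsF (2 equiv), DME, rt
Reagents that add atoms: N-phenylbis(trifluoromethanesulfonimide), FC(F)(F)S(=O)(=O)N(c1ccccc1)S(=O)(=O)C(F)(F)F
Why: Fluoride cleaves the Si–O bond and the regio-defined caesium enolate is O-sulfonylated by PhNTf2 (enol triflate formation from a silyl enol ether), so the tetrasubstituted vinyl triflate forms without enolate equilibration and without touching either stereocentre.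

Step 6
Reactants: 6 (1S,2R)-2,3-dimethyl-4-{[(trifluoromethyl)sulfonyl]oxy}cyclohex-3-en-1-yl acetate; 7 (E)-1,2-bis(4,4,5,5-tetramethyl-1,3,2-dioxaborolan-2-yl)ethene
Product: 8 (1S,2R)-2,3-dimethyl-4-[(E)-2-(4,4,5,5-tetramethyl-1,3,2-dioxaborolan-2-yl)ethenyl]cyclohex-3-en-1-yl acetate
Conditions: 7 (3 equiv), Pd(PPh3)4 (5 mol%), K3PO4, 1,4-dioxane, 80 °C
Reagents that add atoms: none
Why: Suzuki–Miyaura coupling of the vinyl triflate with one boron of the vinylene diboronate, used in excess so that monocoupling prevails, should give the (E)-dienylboronate with retention of alkene geometry.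

Step 7
Reactants: 8 (1S,2R)-2,3-dimethyl-4-[(E)-2-(4,4,5,5-tetramethyl-1,3,2-dioxaborolan-2-yl)ethenyl]cyclohex-3-en-1-yl acetate; 9 4-methoxybenzyl alcohol
Product: 10 (1S,2R)-4-[(E)-2-(4-methoxybenzyloxy)ethenyl]-2,3-dimethylcyclohex-3-en-1-yl acetate (ring B dienol ether: C3 OAc, C4 Me, C5=C10, C10–CH=CH–OPMB)
Conditions: Cu(OAc)2 (2 equiv), Et3N (4 equiv), 9 (excess, neat), 4 Å MS, rt, air
Reagents that add atoms: none
Why: Chan–Lam–Evans-type copper-promoted oxidative C–O coupling of an alkenyl pinacol boronate with an alcohol, which proceeds with retention at the vinyl carbon and so should deliver only the (E)-enol ether that the cycloaddition needs.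

Step 8
Reactants: 10 (1S,2R)-4-[(E)-2-(4-methoxybenzyloxy)ethenyl]-2,3-dimethylcyclohex-3-en-1-yl acetate; 11 but-3-yn-2-one
Product: 12 (3S,4R,5R,8S)-3-acetoxy-7-acetyl-8-(4-methoxybenzyloxy)-4,5-dimethyl bicyclic 6,9(10)-diene (3β-OAc, 4β-Me, 5β-Me, 8α-OPMB)
Conditions: 11 (4 equiv), BHT (cat.), 2,6-di-tert-butyl-4-methylpyridine (5 mol%), toluene, sealed tube, 100 °C
Reagents that add atoms: none
Why: Concerted, asynchronous thermal [4+2] cycloaddition of normal electron demand, of the type known for 2-methyl-1-vinylcyclohexenes with acetylenic esters and for 1-alkoxybutadienes with ynones. Ring A (C5–C6–C7–C8–C9–C10) is closed in one intermolecular cycloaddition that forms C5–C6 and C7–C8 together and leaves a 1,4-cyclohexadiene (C6=C7, C9=C10) that cannot aromatise because C5 is quaternary. The C8 alkoxy group puts the largest HOMO coefficient on C5, which bonds to the unsubstituted β-carbon of the ynone, so the acetyl-bearing carbon C7 ends next to C8. At C5 the ynone approaches the diene face anti to the pseudoaxial C4 methyl (the C3 acetate lies on the same β face), so the C5 methyl ends cis to the C4 methyl. At C8 the (E)-geometry places OPMB outside and the C5 methyl inside, so suprafacial addition gives C8–OPMB trans to the C5 methyl, and an alkyne dienophile raises no endo/exo question. The step needs the (E)-enol ether, secured by the stereospecific steps 6 and 7, because only this isomer can reach the s-cis conformation.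

Step 9
Reactants: 12 the cycloadduct (3S,4R,5R,8S)
Product: 13 (3S,4R,5R,8R,9S,10R)-3-acetoxy-7-acetyl-9β,10β-epoxy-8α-(4-methoxybenzyloxy)-4,5-dimethyl bicyclic 6-ene
Conditions: mCPBA (1.2 equiv), CH2Cl2/aq. NaHCO3, 0 °C
Reagents that add atoms: 3-chloroperoxybenzoic acid, OOC(=O)c1cccc(Cl)c1
Why: Prilezhaev epoxidation, in which the peracid attacks only the electron-rich trisubstituted C9=C10 bond (C6=C7 is deactivated by the acetyl group) and, as with allylic ethers in general, approaches anti to the pseudoaxial C8 OPMB group, so the oxirane oxygen should end on the β face and fix the C10 oxygen cis to the C5 methyl.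

Step 10
Reactants: 13 the 9β,10β-epoxy PMB ether
Product: 14 (3S,4R,5R,8R,9S,10R)-3-acetoxy-7-acetyl-9β,10β-epoxy-4,5-dimethyl bicyclic 6-en-8α-ol
Conditions: DDQ (1.3 equiv), CH2Cl2/pH 7 phosphate buffer, 0 °C
Reagents that add atoms: none
Why: Oxidative cleavage of the 4-methoxybenzyl ether by DDQ (benzylic hydride abstraction, then hydrolysis of the oxocarbenium ion) frees the C8 hydroxyl, and the product alcohol is allylic only to the electron-poor C6=C7 bond and so should not be over-oxidised.

Step 11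
Reactants: 14 the 9β,10β-epoxy-8α-ol
Product: 15 (3S,4R,5R,9R,10R)-3-acetoxy-7-acetyl-9β,10β-epoxy-4,5-dimethyl bicyclic 6-en-8-one
Conditions: Dess–Martin periodinane, NaHCO3, CH2Cl2, 0 °C → rt
Reagents that add atoms: none
Why: Dess–Martin oxidation of the single secondary alcohol gives the C8 ketone under neutral conditions that leave the epoxide and the acetate alone, and removes the C8 stereocentre once it has served as a control element.

Step 12
Reactants: 15 the 9β,10β-epoxy-8-ketone; 16 angelic acid, (Z)-2-methylbut-2-enoic acid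
Product: 17 CNP0196241.1, (3S,4R,5R,9S,10R)-3-acetoxy-7-acetyl-10-hydroxy-4,5-dimethyl-8-oxo bicyclic 6-en-9-yl (Z)-2-methylbut-2-enoate (3β-OAc, 4β-Me, 5β-Me, 9α-O-angeloyl, 10β-OH)
Conditions: 16 (5 equiv), Cs2CO3 (0.3 equiv), DMF, 40 °C
Reagents that add atoms: none
Why: Nucleophilic opening of an α,β-epoxy ketone at the α-carbon (the mode known for 4β,5β-epoxy-3-keto steroids with thiolates, halides and carboxylic acids), in which angelate attacks C9, activated for SN2 displacement by the adjacent carbonyl, from the α face with inversion, while the fully substituted C10 cannot be attacked under these non-ionising conditions and keeps its β oxygen as the tertiary alcohol, and the (Z)-geometry of the acid is preserved in the absence of strong acid or nucleophilic amine catalysts.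

**Compound list**

1 | 2,3-dimethylcyclohex-2-en-1-one | CC1=C(C)C(=O)CCC1 | starting material
2 | (S)-2,3-dimethylcyclohex-2-en-1-ol | CC1=C(C)[C@@H](O)CCC1 | intermediate
3 | (S)-2,3-dimethylcyclohex-2-en-1-yl acetate | CC1=C(C)[C@@H](OC(C)=O)CCC1 | intermediate
4 | (S)-2,3-dimethyl-4-oxocyclohex-2-en-1-yl acetate | CC1=C(C)[C@@H](OC(C)=O)CCC1=O | intermediate
5 | (1S,2R)-4-{[diethoxy(methyl)silyl]oxy}-2,3-dimethylcyclohex-3-en-1-yl acetate | CC1=C(O[Si](C)(OCC)OCC)CC[C@H](OC(C)=O)[C@@H]1C | intermediate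
6 | (1S,2R)-2,3-dimethyl-4-{[(trifluoromethyl)sulfonyl]oxy}cyclohex-3-en-1-yl acetate | CC1=C(OS(=O)(=O)C(F)(F)F)CC[C@H](OC(C)=O)[C@@H]1C | intermediate
7 | (E)-1,2-bis(4,4,5,5-tetramethyl-1,3,2-dioxaborolan-2-yl)ethene | CC1(C)OB(/C=C/B2OC(C)(C)C(C)(C)O2)OC1(C)C | starting material
8 | (1S,2R)-2,3-dimethyl-4-[(E)-2-(4,4,5,5-tetramethyl-1,3,2-dioxaborolan-2-yl)ethenyl]cyclohex-3-en-1-yl acetate | CC1=C(/C=C/B2OC(C)(C)C(C)(C)O2)CC[C@H](OC(C)=O)[C@@H]1C | intermediate
9 | 4-methoxybenzyl alcohol | COc1ccc(CO)cc1 | starting material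
10 | (1S,2R)-4-[(E)-2-(4-methoxybenzyloxy)ethenyl]-2,3-dimethylcyclohex-3-en-1-yl acetate | CC1=C(/C=C/OCc2ccc(OC)cc2)CC[C@H](OC(C)=O)[C@@H]1C | intermediate
11 | but-3-yn-2-one | CC(=O)C#C | starting material
12 | (3S,4R,5R,8S)-3-acetoxy-7-acetyl-8-(4-methoxybenzyloxy)-4,5-dimethyl bicyclic 6,9(10)-diene | CC(=O)C1=C[C@]2(C)[C@@H](C)[C@@H](OC(C)=O)CCC2=C[C@@H]1OCc1ccc(OC)cc1 | intermediate
13 | (3S,4R,5R,8R,9S,10R)-3-acetoxy-7-acetyl-9β,10β-epoxy-8α-(4-methoxybenzyloxy)-4,5-dimethyl bicyclic 6-ene | CC(=O)C1=C[C@]2(C)[C@@H](C)[C@@H](OC(C)=O)CC[C@@]23O[C@H]3[C@@H]1OCc1ccc(OC)cc1 | intermediate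
14 | (3S,4R,5R,8R,9S,10R)-3-acetoxy-7-acetyl-9β,10β-epoxy-4,5-dimethyl bicyclic 6-en-8α-ol | CC(=O)C1=C[C@]2(C)[C@@H](C)[C@@H](OC(C)=O)CC[C@@]23O[C@H]3[C@@H]1O | intermediate
15 | (3S,4R,5R,9R,10R)-3-acetoxy-7-acetyl-9β,10β-epoxy-4,5-dimethyl bicyclic 6-en-8-one | CC(=O)C1=C[C@]2(C)[C@@H](C)[C@@H](OC(C)=O)CC[C@@]23O[C@H]3C1=O | intermediate
16 | angelic acid, (Z)-2-methylbut-2-enoic acid | C/C=C(/C)C(=O)O | starting material
17 | CNP0196241.1, (3S,4R,5R,9S,10R)-3-acetoxy-7-acetyl-10-hydroxy-4,5-dimethyl-8-oxo bicyclic 6-en-9-yl (Z)-2-methylbut-2-enoate | C/C=C(/C)C(=O)O[C@@H]1C(=O)C(C(C)=O)=C[C@]2(C)[C@@H](C)[C@@H](OC(C)=O)CC[C@]12O | target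

**Step count**

Total: 12 steps. Longest linear sequence: 12 steps (1 → 17); compounds 7, 9, 11 and 16 are purchased.

**Steps most likely to fail**

Step 8 (Diels–Alder). The s-cis conformer is strained by the inside C5 methyl, so the cycloaddition may be slower than polymerisation of the ynone or thermal decay of the enol ether. Fallback, from 10 back to 12: replace the ynone by the smaller and more electrophilic propynal (C#CC=O) under the same thermal regime, which should give the 7-formyl cycloadduct F1 with the same regio- and facial control. Methylmagnesium bromide in THF at −78 °C adds to the aldehyde ahead of the acetate and gives the 7-(1-hydroxyethyl) carbinol F2 as a mixture of carbinol epimers. Oxidation with MnO2 in CH2Cl2 then gives 12.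

Step 9 (epoxidation). The peracid may attack the α face despite the C8 OPMB group, because the β face is flanked by the C5 methyl; facial selectivity would then be poor and step 12 would end in the 9,10-bis-epimer. Fallback, from 12 back to 15: invert C8 and let the hydroxyl direct the oxidant. DDQ (CH2Cl2/pH 7 buffer, 0 °C) gives the 8α-alcohol F3. Mitsunobu reaction with formic acid (PPh3, DIAD, THF) gives the 8β-formate F4 with inversion. KHCO3 in MeOH at 0 °C cleaves the formate ahead of the acetate and gives the 8β-alcohol F5. VO(acac)2/t-BuOOH in CH2Cl2 epoxidises C9=C10 syn to the hydroxyl and gives the 9β,10β-epoxy-8β-ol F6. Dess–Martin oxidation then gives 15.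

Step 12 (epoxide opening). Substitution by the hindered, weakly nucleophilic angelate may be sluggish, and on prolonged heating the β-hydroxy ketone product may lose water or undergo retro-aldol cleavage. Fallback, from 15 back to 17: bring in the C9 oxygen with the small formate ion and acylate afterwards. Caesium formate/formic acid in DMF at rt opens 15 at C9 to the 9α-formyloxy-10β-hydroxy ketone F7. KHCO3 in MeOH at 0 °C gives the 9α,10β-dihydroxy ketone F8. Angelic acid 16 is converted with 2,4,6-trichlorobenzoyl chloride and Et3N into angelic 2,4,6-trichlorobenzoic anhydride F9, which acylates the secondary C9 hydroxyl of F8 in toluene at 80 °C without DMAP (Yamaguchi esterification) to give 17.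

Further compounds
F1 | step 8 | (3S,4R,5R,8S)-3-acetoxy-7-formyl-8-(4-methoxybenzyloxy)-4,5-dimethyl bicyclic 6,9(10)-diene | O=CC1=C[C@]2(C)[C@@H](C)[C@@H](OC(C)=O)CCC2=C[C@@H]1OCc1ccc(OC)cc1
F2 | step 8 | (3S,4R,5R,8S)-3-acetoxy-7-(1-hydroxyethyl)-8-(4-methoxybenzyloxy)-4,5-dimethyl bicyclic 6,9(10)-diene (carbinol epimers) | CC(O)C1=C[C@]2(C)[C@@H](C)[C@@H](OC(C)=O)CCC2=C[C@@H]1OCc1ccc(OC)cc1
F3 | step 9 | 3β-acetoxy-7-acetyl-4β,5β-dimethyl bicyclic 6,9(10)-dien-8α-ol | CC(=O)C1=C[C@]2(C)[C@@H](C)[C@@H](OC(C)=O)CCC2=C[C@@H]1O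
F4 | step 9 | 3β-acetoxy-7-acetyl-4β,5β-dimethyl bicyclic 6,9(10)-dien-8β-yl formate | CC(=O)C1=C[C@]2(C)[C@@H](C)[C@@H](OC(C)=O)CCC2=C[C@H]1OC=O
F5 | step 9 | 3β-acetoxy-7-acetyl-4β,5β-dimethyl bicyclic 6,9(10)-dien-8β-ol | CC(=O)C1=C[C@]2(C)[C@@H](C)[C@@H](OC(C)=O)CCC2=C[C@H]1O
F6 | step 9 | 3β-acetoxy-7-acetyl-9β,10β-epoxy-4β,5β-dimethyl bicyclic 6-en-8β-ol | CC(=O)C1=C[C@]2(C)[C@@H](C)[C@@H](OC(C)=O)CC[C@@]23O[C@H]3[C@H]1O
F7 | step 12 | 3β-acetoxy-7-acetyl-10β-hydroxy-4β,5β-dimethyl-8-oxo bicyclic 6-en-9α-yl formate | O=CO[C@@H]1C(=O)C(C(C)=O)=C[C@]2(C)[C@@H](C)[C@@H](OC(C)=O)CC[C@]12O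
F8 | step 12 | 3β-acetoxy-7-acetyl-9α,10β-dihydroxy-4β,5β-dimethyl bicyclic 6-en-8-one | O[C@@H]1C(=O)C(C(C)=O)=C[C@]2(C)[C@@H](C)[C@@H](OC(C)=O)CC[C@]12O
F9 | step 12 | angelic 2,4,6-trichlorobenzoic anhydride | C/C=C(/C)C(=O)OC(=O)c1c(Cl)cc(Cl)cc1Cl
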